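## Structural features

The target is an achiral diaryl ether. Ring A is a salicylic acid, numbered C1 (CO2H), C2 (OH), C3 (prenyl), C4 and C5 (H), C6 (ether oxygen). Ring B is numbered C1′ (CH2OH), C2′ (ether oxygen), C3′ (OH), C5′ (CH3), so its methyl group lies para to the ether oxygen. There is no stereocentre, and the only alkene, the trisubstituted prenyl double bond, has no E/Z element. Both ether carbons carry two ortho substituents (C6 next to the carboxyl-bearing C1; C2′ between C1′ and C3′), which makes the ether bond a poor candidate for direct coupling. The fragile groups are: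

- the prenyl group beside the C2 phenol, which closes to a chroman under strong acid and would not survive hydrogenolysis;
- the electron-rich benzylic alcohol, which can ionise and could be trapped by the free acid as an eight-membered lactone;
- the carboxyl group, whose esters resist attack at the carbonyl because C1 is flanked on both sides.

The real difficulty is the contiguous C6–C1–C2–C3 pattern of ring A with the hindered ether attached, combined with protecting groups that can be removed without a boron trihalide or forcing saponification. The key step exploits the carboxyl carbon flanked by two oxygens: C1, C2, C3 and C4 of ring A map onto C3, C4, C5 and C6 of a 3-carboalkoxy-2-pyrone, and C5 and C6 with the ether oxygen are the two carbons of an aryl ynol ether.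

## Logic of the disconnections

30 ⇒ 29. The O–allyl bond of an allyl ester is the last bond to be broken. A carboxyl between two ortho substituents is cleaved far more easily at the allylic carbon than at the carbonyl, so the acid can be released last under neutral conditions. The demand on the forward step is that morpholine captures the allyl fragment faster than the phenols do.

29 ⇒ 28. Three O-protecting bonds are restored in one retrosynthetic move: the methoxymethyl acetal on the C3′ oxygen, the silyl ether on the benzylic oxygen and the acetyl group on the C2 oxygen. The first two are needed for the organolithium step and the hot cycloaddition, the third for the diene. The forward step must use acid mild enough for the prenyl group and the benzylic alcohol.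

28 ⇒ 13 + 26 (key disconnection). The C1–C6 and C4–C5 bonds of ring A are cut. This divides the molecule into two halves of similar size, brings all four contiguous substituents of ring A and the ether oxygen in already attached, and avoids any coupling at the hindered ether. The forward step needs an electron-poor diene, a storable terminal ynol ether, and regiochemistry fixed by the polarity of both partners. The atom map was checked and is consistent: the oxygen-bearing alkyne carbon ends up next to the ester. Two design choices differ from the simplest version of this pair (a methyl ether at the pyrone C4 oxygen and a methyl ester):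

- The C4 oxygen of 13 is acetylated. An ether there would donate into the diene and would later need a boron trihalide, which the prenyl group, the acetal and the silyl ether would not tolerate.
- The ester is allyl. A methyl ester between two ortho substituents would be very hard to saponify.

13 ⇒ 12 ⇒ 10. After the O–acetyl bond, the ring O1–C2 bond of the pyrone is cut. The ring oxygen becomes a masked formyl oxygen (a methyl enol ether) and the lactone carbonyl becomes one ester of a malonate. The forward closure needs only dilute aqueous acid, which the prenyl group must survive.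

10 ⇒ 7 + 8. The C3–C4 bond of the future pyrone is an acyl–malonate bond. It is formed from an acid chloride (9, made in the flask from 7) and the magnesium enolate of 8. The demand is an acid chloride made without HCl, because of the alkene and the enol ether.

7 ⇒ 6 ⇒ 4. The acid comes from its methyl ester. The bond between the α-carbon and the methoxymethylidene carbon, and the O–CH3 bond, are then cut, which leads to a simple ester and a one-carbon formate unit.

4 ⇒ 1 + 2. The C2–C3 bond of the hexenoate is cut as a [3,3] shift. This places the trisubstituted alkene without any alkylation by a prenyl halide.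

26 ⇒ 23 ⇒ 22 ⇒ 21. The alkyne is traced to an (E)-1,2-dichlorovinyl ether, the silyl ether to the alcohol, and the alcohol to the aldehyde. The aldehyde is kept through the O-vinylation and reduced just before the organolithium step.

21 ⇒ 18 + 19. The aryl O–C(vinyl) bond is cut, so that both alkyne carbons come from trichloroethylene. The forward step requires the C2′ oxygen to be the only free phenol.

18 ⇒ 17 ⇒ 16. The methoxymethyl group is placed on the C3′ oxygen of a catechol aldehyde. The catechol comes from a methyl ether, because the oxygen that must become the free C3′ phenol is the methoxy oxygen of the starting phenol. The forward step must distinguish two phenoxides of one dianion.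

16 ⇒ 14. The aryl C–CHO bond is cut. In 14 the only free position ortho to the hydroxyl is the one required, and the methyl group is already para to the future ether oxygen.

## Other disconnections considered

Alternative 1: Ring B is cut at C1′–C2′ and C4′–C5′, which leads back to the ring A aryloxyacetone A1 and the silyloxy ynone A2.
- Forward key step: a base adds the oxygen-bearing methylene carbon of A1 to the β-carbon of A2. The acetyl methyl group then condenses with the ynone carbonyl and water is lost, giving the phenol A3.
- In its favour: ring B arrives with its C3′ phenol free and correctly placed. No ynol ether and no prolonged heating are needed. The ether oxygen is attached to ring A by a simple phenol alkylation.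
- Against it here: A1 has two enolisable positions and the Michael adduct has two aldol modes; closure in the other sense would put the methyl group next to the ether oxygen. The base must also spare the dioxinone. In addition, A1 needs a ring A whose prenyl group sits ortho to the acetal oxygen and not ortho to the free phenol, which ordinary phenol prenylation does not deliver.
- Comparison: the two plans are equal in convergence and in forming two skeletal bonds in one operation. Alternative 1 is the better on thermal mildness and on delivering a free phenol directly. The pyrone plan is the better on regiochemical certainty, because its orientation follows from the polarity of both partners and not from a choice between enolates. Step counts should be similar, since the effort saved on ring B is spent on a regiodefined ring A.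

Alternative 2: The bond between the ether oxygen and C2′ is traced back to a spirocycle. The diaryl ether acid A6 would come from the grisadienedione A5, and A5 from the benzophenone A4.
- Forward key step: two-electron oxidation of the ring B phenol of A4 (PhI(OAc)2, a trivalent iodine reagent, or an anode) makes C2′ cationic. The C6 oxygen of ring A captures it with loss of its methoxymethyl group, closing the five-membered furanone of A5. Hydroxide attack at the furanone carbonyl and cleavage of the bond to the spiro carbon then rearomatise ring B and give A6.
- In its favour: the hindered ether bond is made intramolecularly. The spiro centre is racemic but is destroyed again, so no stereocontrol is needed. No thermally sensitive ynol ether is involved. The ring opening releases the carboxylic acid without any ester cleavage, and on this point it is the better of the two plans.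
- Against it here: the oxidised phenol has free ortho and para positions (C4′, C6′) where external nucleophiles can intercept it. The internal nucleophile is an acetal oxygen, a weak one. The prenyl alkene and ring A are themselves oxidisable, and the cyclohexadienone of A5 can dimerise. A4 is a benzophenone with four ortho substituents, and making it needs an aryl–metal addition and an oxidation.
- Comparison: the chosen plan has a single pericyclic pathway with one regiochemical issue. Alternative 2 must win two contests of chemoselectivity, the site of oxidation and the site of hydroxide attack. It is likely to be two to four steps longer because of the redox adjustments around A4.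

Alternative 3: Ring A is cut at C1–C2, C2–C3 and C5–C6, giving the cyclobutenone A7 and the same ynol ether 26 that the chosen plan uses.
- Forward key step (Danheiser benzannulation): heating opens A7 to a vinylketene, which adds to 26 in a [2+2] sense. Four-electron ring opening and six-electron ring closure of the resulting dienylketene give the phenol A8.
- In its favour: alkoxyalkynes are classical partners of vinylketenes. The regiochemistry (ether oxygen meta to the new phenol, prenyl ortho to it) is as dependable as in the chosen plan, so the two are equal on that point. The cascade should run at a lower temperature than a pyrone cycloaddition, which is better for the ynol ether.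
- Against it here: A7 is a cyclobutenone substituted only at C4, a volatile compound prone to polymerisation and hard to prepare. A8 lacks the carboxyl carbon, so C1 must afterwards be metallated between its two oxygens and carboxylated. That needs protection of the new phenol and has to compete with metallation next to the acetal on ring B.
- Comparison: both plans rely on the same ynol ether. The pyrone brings in the carboxyl carbon and the C2 oxygen at the right oxidation level, so the chosen plan should be three or four steps shorter after the ring-forming event. Alternative 3 has the gentler ring formation.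

Key step: step 14

Remark on the chemistry: the locants used in the text are those defined under "Structural features"; compound names use systematic locants. The enol ether geometries drawn for 6, 7, 9 and 10 are the expected E forms, and this geometry is lost in step 5, so either isomer serves.

## Steps

Step 1
Reactants: 1 2-methylbut-3-en-2-ol; 2 trimethyl orthoacetate
Product: 4 methyl 5-methylhex-4-enoate, via mixed ketene acetal 3 (not isolated)
Conditions: EtCO2H (cat.), neat, 110 → 140 °C, MeOH distilled off
Reagents that add atoms: none
Why: Johnson–Claisen rearrangement: acid-catalysed exchange gives the allyl ketene acetal 3, whose [3,3] shift forms the new C–C bond at the unsubstituted alkene terminus and leaves the trisubstituted (prenyl-type) double bond.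

Step 2
Reactants: 4 methyl 5-methylhex-4-enoate
Product: 6 methyl (2E)-2-(methoxymethylidene)-5-methylhex-4-enoate, via sodium formyl ester enolate 5 (not isolated)
Conditions: NaH, HCO2Me, THF, 0 °C → rt; then MeOTs, K2CO3, DMF, rt
Reagents that add atoms: methyl formate, COC=O; methyl 4-methylbenzenesulfonate, COS(=O)(=O)c1ccc(C)cc1
Why: Crossed Claisen condensation with the non-enolisable formate is driven by formation of the stabilised enolate 5; the hard sulfonate ester then alkylates the enolate oxygen, the standard entry to β-methoxyacrylates, with the E isomer expected as the more stable one.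

Step 3
Reactants: 6 methyl (2E)-2-(methoxymethylidene)-5-methylhex-4-enoate
Product: 7 (2E)-2-(methoxymethylidene)-5-methylhex-4-enoic acid
Conditions: LiOH·H2O, THF/MeOH/H2O, 50 °C; then 1 M HCl to pH 3, 0 °C
Reagents that add atoms: lithium hydroxide, [Li+].[OH-]
Why: Saponification at the ester carbonyl; the β-methoxy enol ether is inert to hydroxide, and cold, brief acidification avoids its hydrolysis.

Step 4
Reactants: 7 (2E)-2-(methoxymethylidene)-5-methylhex-4-enoic acid; 8 di(prop-2-enyl) propanedioate (diallyl malonate)
Product: 10 di(prop-2-enyl) 2-[(2E)-2-(methoxymethylidene)-5-methylhex-4-enoyl]propanedioate, via acid chloride 9 (not isolated)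
Conditions: Me2C=C(Cl)NMe2, CH2Cl2, 0 °C → rt; then 8, MgCl2, Et3N, MeCN, 0 °C → rt
Reagents that add atoms: none
Why: The chloroenamine converts the acid into its chloride without releasing HCl, so the alkene and the enol ether are not exposed to acid; C-acylation of the magnesium enolate of the malonate is driven by formation of the chelated tricarbonyl enolate and stops after one acylation.

Step 5
Reactants: 10 di(prop-2-enyl) 2-[(2E)-2-(methoxymethylidene)-5-methylhex-4-enoyl]propanedioate
Product: 12 prop-2-enyl 4-hydroxy-5-(3-methylbut-2-enyl)-2-oxo-2H-pyran-3-carboxylate, via hydroxymethylidene tricarbonyl 11 (not isolated)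
Conditions: 1 M aq HCl, THF, rt → 40 °C
Reagents that add atoms: water, O
Why: Aqueous acid hydrolyses the vinylogous ester to the chelated enol 11, whose hydroxyl lies cis to the acyl group and attacks one ester carbonyl in a 6-exo-trig lactonisation with loss of allyl alcohol; this is the cyclisation type that turns 3,5-dioxo esters and 5-alkoxy-2,4-dienoates into 2-pyrones, and it is driven by the conjugated, hydrogen-bonded 4-hydroxy-2-pyrone.

Step 6
Reactants: 12 prop-2-enyl 4-hydroxy-5-(3-methylbut-2-enyl)-2-oxo-2H-pyran-3-carboxylate
Product: 13 prop-2-enyl 4-acetoxy-5-(3-methylbut-2-enyl)-2-oxo-2H-pyran-3-carboxylate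
Conditions: Ac2O, Et3N, DMAP (cat.), CH2Cl2, 0 °C
Reagents that add atoms: acetic anhydride, CC(=O)OC(C)=O
Why: O-acylation of the vinylogous acid at the C4 oxygen; C3 and C5 are both substituted, so no C-acylation or acyl shift can follow. The acetyl group removes the acidic OH, which would add across the ynol ether, and reduces oxygen donation into the diene.

Step 7
Reactants: 14 creosol (2-methoxy-4-methylphenol)
Product: 16 2-hydroxy-3-methoxy-5-methylbenzaldehyde, via ortho-hydroxymethyl phenol 15 (not isolated)
Conditions: MgCl2, Et3N, (CH2O)n, MeCN, reflux; 1 M HCl
Reagents that add atoms: paraformaldehyde (as formaldehyde), C=O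
Why: Magnesium-mediated ortho-formylation: the magnesium phenoxide delivers formaldehyde to the only free ortho position, and a second formaldehyde oxidises the benzylic alkoxide 15 by hydride transfer.

Step 8
Reactants: 16 2-hydroxy-3-methoxy-5-methylbenzaldehyde
Product: 17 2,3-dihydroxy-5-methylbenzaldehyde
Conditions: BBr3, CH2Cl2, −78 °C → rt; H2O
Reagents that add atoms: none
Why: Lewis-acid ether cleavage: boron binds the ether oxygen and bromide attacks the methyl carbon (SN2); aryl aldehydes tolerate the reagent and are restored on hydrolysis.

Step 9
Reactants: 17 2,3-dihydroxy-5-methylbenzaldehyde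
Product: 18 2-hydroxy-3-(methoxymethoxy)-5-methylbenzaldehyde
Conditions: NaH (2.1 equiv), DMF, 0 °C; MOMCl (1.0 equiv), 0 °C → rt
Reagents that add atoms: chloromethyl methyl ether, COCCl
Why: Williamson alkylation of the dianion: the C2 phenoxide is conjugated to and chelated with the formyl group, so the C3 phenoxide is the more nucleophilic and takes the single equivalent of electrophile.

Step 10
Reactants: 18 2-hydroxy-3-(methoxymethoxy)-5-methylbenzaldehyde; 19 trichloroethylene
Product: 21 2-{[(E)-1,2-dichloroethenyl]oxy}-3-(methoxymethoxy)-5-methylbenzaldehyde, via dichloroacetylene 20 (not isolated)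
Conditions: K2CO3, DMF, 70 °C
Reagents that add atoms: none
Why: O-Dichlorovinylation of a phenol: carbonate eliminates HCl from 19 to give 20 in solution, the phenoxide adds to it and the vinyl anion is protonated anti, which gives the E isomer.

Step 11
Reactants: 21 2-{[(E)-1,2-dichloroethenyl]oxy}-3-(methoxymethoxy)-5-methylbenzaldehyde
Product: 22 [2-{[(E)-1,2-dichloroethenyl]oxy}-3-(methoxymethoxy)-5-methylphenyl]methanol
Conditions: NaBH4, THF/MeOH, 0 °C
Reagents that add atoms: none
Why: Borohydride reduction of the aldehyde only; the vinyl chlorides and the acetal are inert to NaBH4.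

Step 12
Reactants: 22 [2-{[(E)-1,2-dichloroethenyl]oxy}-3-(methoxymethoxy)-5-methylphenyl]methanol
Product: 23 tert-butyl{[2-{[(E)-1,2-dichloroethenyl]oxy}-3-(methoxymethoxy)-5-methylphenyl]methoxy}dimethylsilane
Conditions: TBSCl, imidazole, DMF, rt
Reagents that add atoms: tert-butyl(chloro)dimethylsilane, CC(C)(C)[Si](C)(C)Cl
Why: Imidazole-mediated silylation of a primary alcohol; the silyl ether carries the benzylic oxygen through the organolithium step and the hot cycloaddition, where a free hydroxyl would add to the ynol ether.

Step 13
Reactants: 23 tert-butyl{[2-{[(E)-1,2-dichloroethenyl]oxy}-3-(methoxymethoxy)-5-methylphenyl]methoxy}dimethylsilane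
Product: 26 tert-butyl{[2-(ethynyloxy)-3-(methoxymethoxy)-5-methylphenyl]methoxy}dimethylsilane, via aryl chloroethynyl ether 24 (not isolated), via lithium aryloxyacetylide 25 (not isolated)
Conditions: n-BuLi (2.3 equiv), THF, −78 → −40 °C; H2O, −78 °C → 0 °C
Reagents that add atoms: none
Why: Ynol ether synthesis from a 1,2-dichlorovinyl ether: deprotonation of the vinylic C–H and elimination of LiCl give 24, chlorine–lithium exchange gives 25, and cold protonation releases the terminal ynol ether; the two ortho substituents shield it against oligomerisation.

Step 14
Reactants: 13 prop-2-enyl 4-acetoxy-5-(3-methylbut-2-enyl)-2-oxo-2H-pyran-3-carboxylate; 26 tert-butyl{[2-(ethynyloxy)-3-(methoxymethoxy)-5-methylphenyl]methoxy}dimethylsilane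
Product: 28 prop-2-enyl 2-acetoxy-6-[2-({[tert-butyl(dimethyl)silyl]oxy}methyl)-6-(methoxymethoxy)-4-methylphenoxy]-3-(3-methylbut-2-enyl)benzoate, via bridged bicyclic lactone 27 (not isolated)
Conditions: 26 (1.5 equiv, in two portions), PhMe, 4 Å MS, sealed tube, 110 → 130 °C
Reagents that add atoms: none
Why: Inverse-electron-demand Diels–Alder reaction: the C3 ester and the lactone carbonyl lower the LUMO of the pyrone diene (C3 to C6), and the aryloxy oxygen raises the HOMO of the alkyne. Bond formation is asynchronous: the nucleophilic terminal alkyne carbon attacks the electrophilic C6 first, and the oxygen-bearing carbon then closes onto C3, which carries the malonate-type charge. This polarity match is the regiocontrol the step needs, and it places the aryloxy group beside the ester (ring A C6). The bridged lactone 27 does not persist at this temperature: retro-[4+2] loss of CO2 gives the benzoate directly, because the dienophile is an alkyne and no elimination or oxidation is required. Ring A is thus closed by an intermolecular [4+2] cycloaddition followed by a [4+2] cycloreversion, which forms its C1–C6 and C4–C5 bonds. No stereocentre is created in 28; the two bridgehead centres of 27 are transient and racemic. The unactivated prenyl and allyl alkenes cannot compete with the electron-rich alkyne, and the acetyl group makes the diene more electron-poor than an alkoxy group would. The closest known reaction type is the cycloaddition of 3-carbomethoxy-2-pyrones with ketene acetals, ynamines and alkoxyalkynes followed by CO2 loss to give salicylate derivatives.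

Step 15
Reactants: 28 prop-2-enyl 2-acetoxy-6-[2-({[tert-butyl(dimethyl)silyl]oxy}methyl)-6-(methoxymethoxy)-4-methylphenoxy]-3-(3-methylbut-2-enyl)benzoate
Product: 29 prop-2-enyl 2-hydroxy-6-[2-hydroxy-6-(hydroxymethyl)-4-methylphenoxy]-3-(3-methylbut-2-enyl)benzoate
Conditions: HCl (1.25 M in MeOH), THF, 0 °C → rt
Reagents that add atoms: none
Why: Acid-catalysed acetal exchange removes the methoxymethyl group as dimethoxymethane, so no free formaldehyde reaches the electron-rich ring; the primary silyl ether is solvolysed and the aryl acetate transesterified. The doubly ortho-substituted allyl ester does not exchange and keeps the carboxyl masked, so the benzylic position cannot be trapped as a lactone; any acetate left over is removed by morpholine in step 16 and converges on 30.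

Step 16
Reactants: 29 prop-2-enyl 2-hydroxy-6-[2-hydroxy-6-(hydroxymethyl)-4-methylphenoxy]-3-(3-methylbut-2-enyl)benzoate
Product: 30 2-hydroxy-6-[2-hydroxy-6-(hydroxymethyl)-4-methylphenoxy]-3-(3-methylbut-2-enyl)benzoic acid
Conditions: Pd(PPh3)4 (5 mol %), morpholine (10 equiv), THF, rt; NaHCO3 extraction, then citric acid to pH 3, 0 °C
Reagents that add atoms: none
Why: Tsuji–Trost deallylation: zerovalent palladium ionises the ester at the allylic carbon, which is insensitive to the shielding of the carbonyl, and morpholine traps the π-allyl complex; the prenyl group has no leaving group and is untouched, and any phenol allylated in passing is deallylated by the same reagents.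

## Compound list

1 | 2-methylbut-3-en-2-ol | CC(C)(O)C=C | starting material
2 | trimethyl orthoacetate (1,1,1-trimethoxyethane) | CC(OC)(OC)OC | starting material
3 | 3-[(1-methoxyethenyl)oxy]-3-methylbut-1-ene (mixed ketene acetal) | C=C(OC)OC(C)(C)C=C | intermediate
4 | methyl 5-methylhex-4-enoate | COC(=O)CCC=C(C)C | intermediate
5 | sodium enolate of methyl 2-formyl-5-methylhex-4-enoate (configurationally labile) | [Na+].[O-]C=C(CC=C(C)C)C(=O)OC | intermediate
6 | methyl (2E)-2-(methoxymethylidene)-5-methylhex-4-enoate | CO/C=C(CC=C(C)C)/C(=O)OC | intermediate
7 | (2E)-2-(methoxymethylidene)-5-methylhex-4-enoic acid | CO/C=C(CC=C(C)C)/C(=O)O | intermediate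
8 | di(prop-2-enyl) propanedioate (diallyl malonate) | C=CCOC(=O)CC(=O)OCC=C | starting material
9 | (2E)-2-(methoxymethylidene)-5-methylhex-4-enoyl chloride | CO/C=C(CC=C(C)C)/C(=O)Cl | intermediate
10 | di(prop-2-enyl) 2-[(2E)-2-(methoxymethylidene)-5-methylhex-4-enoyl]propanedioate | CO/C=C(CC=C(C)C)/C(=O)C(C(=O)OCC=C)C(=O)OCC=C | intermediate
11 | di(prop-2-enyl) 2-[(2Z)-2-(hydroxymethylidene)-5-methylhex-4-enoyl]propanedioate (chelated enol of the formyl compound) | O/C=C(/CC=C(C)C)C(=O)C(C(=O)OCC=C)C(=O)OCC=C | intermediate
12 | prop-2-enyl 4-hydroxy-5-(3-methylbut-2-enyl)-2-oxo-2H-pyran-3-carboxylate | C=CCOC(=O)C1=C(O)C(CC=C(C)C)=COC1=O | intermediate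
13 | prop-2-enyl 4-acetoxy-5-(3-methylbut-2-enyl)-2-oxo-2H-pyran-3-carboxylate | C=CCOC(=O)C1=C(OC(C)=O)C(CC=C(C)C)=COC1=O | intermediate
14 | creosol (2-methoxy-4-methylphenol) | COc1cc(C)ccc1O | starting material
15 | 2-(hydroxymethyl)-6-methoxy-4-methylphenol (as its magnesium salt) | COc1cc(C)cc(CO)c1O | intermediate
16 | 2-hydroxy-3-methoxy-5-methylbenzaldehyde | COc1cc(C)cc(C=O)c1O | intermediate
17 | 2,3-dihydroxy-5-methylbenzaldehyde | Cc1cc(O)c(O)c(C=O)c1 | intermediate
18 | 2-hydroxy-3-(methoxymethoxy)-5-methylbenzaldehyde | COCOc1cc(C)cc(C=O)c1O | intermediate
19 | trichloroethylene | ClC=C(Cl)Cl | starting material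
20 | dichloroacetylene | ClC#CCl | intermediate
21 | 2-{[(E)-1,2-dichloroethenyl]oxy}-3-(methoxymethoxy)-5-methylbenzaldehyde | Cl/C=C(/Cl)Oc1c(OCOC)cc(C)cc1C=O | intermediate
22 | [2-{[(E)-1,2-dichloroethenyl]oxy}-3-(methoxymethoxy)-5-methylphenyl]methanol | Cl/C=C(/Cl)Oc1c(OCOC)cc(C)cc1CO | intermediate
23 | tert-butyl{[2-{[(E)-1,2-dichloroethenyl]oxy}-3-(methoxymethoxy)-5-methylphenyl]methoxy}dimethylsilane | Cl/C=C(/Cl)Oc1c(OCOC)cc(C)cc1CO[Si](C)(C)C(C)(C)C | intermediate
24 | tert-butyl{[2-[(chloroethynyl)oxy]-3-(methoxymethoxy)-5-methylphenyl]methoxy}dimethylsilane | ClC#COc1c(OCOC)cc(C)cc1CO[Si](C)(C)C(C)(C)C | intermediate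
25 | lithium acetylide of 26 | [Li]C#COc1c(OCOC)cc(C)cc1CO[Si](C)(C)C(C)(C)C | intermediate
26 | tert-butyl{[2-(ethynyloxy)-3-(methoxymethoxy)-5-methylphenyl]methoxy}dimethylsilane | C#COc1c(OCOC)cc(C)cc1CO[Si](C)(C)C(C)(C)C | intermediate
27 | racemic prop-2-enyl 8-acetoxy-5-[2-({[tert-butyl(dimethyl)silyl]oxy}methyl)-6-(methoxymethoxy)-4-methylphenoxy]-7-(3-methylbut-2-enyl)-3-oxo-2-oxabicyclo[2.2.2]octa-5,7-diene-4-carboxylate (bridgeheads fixed relative to each other by the bicycle) | O=C1OC2C(CC=C(C)C)=C(OC(C)=O)C1(C(=O)OCC=C)C(Oc3c(OCOC)cc(C)cc3CO[Si](C)(C)C(C)(C)C)=C2 | intermediate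
28 | prop-2-enyl 2-acetoxy-6-[2-({[tert-butyl(dimethyl)silyl]oxy}methyl)-6-(methoxymethoxy)-4-methylphenoxy]-3-(3-methylbut-2-enyl)benzoate | CC(C)=CCc1ccc(Oc2c(OCOC)cc(C)cc2CO[Si](C)(C)C(C)(C)C)c(C(=O)OCC=C)c1OC(C)=O | intermediate
29 | prop-2-enyl 2-hydroxy-6-[2-hydroxy-6-(hydroxymethyl)-4-methylphenoxy]-3-(3-methylbut-2-enyl)benzoate | CC(C)=CCc1ccc(Oc2c(O)cc(C)cc2CO)c(C(=O)OCC=C)c1O | intermediate
30 | 2-hydroxy-6-[2-hydroxy-6-(hydroxymethyl)-4-methylphenoxy]-3-(3-methylbut-2-enyl)benzoic acid | CC(C)=CCc1ccc(Oc2c(O)cc(C)cc2CO)c(C(=O)O)c1O | target

## Step count and least certain steps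

Total: 16 steps. Longest linear sequence: 10 steps (steps 7 to 16, from creosol 14). The pyrone branch (steps 1 to 6) joins at step 14.

Step 14 (key step).
- What may go wrong: the cycloaddition may be slower than the thermal consumption of the ynol ether (oligomerisation, or addition of traces of water or acid across the triple bond). An acyloxy group at C4 and an alkyl group at C5 leave the diene only moderately electron-poor, and the bond to C3 must form next to a bulky aryloxy group. Acetyl transfer from the vinylogous anhydride is a second drain.
- Fallback, changing the diene and not only the conditions: the route is left at 12 and comes back at 29. The C4 oxygen of 12 is converted (Tf2O, Et3N, CH2Cl2, −78 °C) into the vinyl triflate prop-2-enyl 5-(3-methylbut-2-enyl)-2-oxo-4-{[(trifluoromethyl)sulfonyl]oxy}-2H-pyran-3-carboxylate F1. This diene has an acceptor in place of a donor at C4 and should combine with 26 well below 100 °C. After CO2 loss it should give the aryl triflate prop-2-enyl 6-[2-({[tert-butyl(dimethyl)silyl]oxy}methyl)-6-(methoxymethoxy)-4-methylphenoxy]-3-(3-methylbut-2-enyl)-2-{[(trifluoromethyl)sulfonyl]oxy}benzoate F2. S–O cleavage with Et4NOH in dioxane at rt would unmask the phenol prop-2-enyl 2-hydroxy-6-[2-({[tert-butyl(dimethyl)silyl]oxy}methyl)-6-(methoxymethoxy)-4-methylphenoxy]-3-(3-methylbut-2-enyl)benzoate F3. F3, treated as in step 15, rejoins the route at 29.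

Step 5.
- What may go wrong: incomplete ring closure of the tricarbonyl, or acid-induced addition of water or of the new C4 hydroxyl to the prenyl double bond during the time the lactonisation needs.
- Fallback, closing the ring by the C3–C4 bond instead of the O1–C2 bond: it sets out from the enolate 5 (formed from 4 in the first stage of step 2) and comes back at 12. The enolate 5 in THF at −78 °C is O-acylated with prop-2-enyl 3-chloro-3-oxopropanoate F4 (from potassium allyl malonate and oxalyl chloride). This gives the enol ester methyl (2Z)-5-methyl-2-({[3-oxo-3-(prop-2-enyloxy)propanoyl]oxy}methylidene)hex-4-enoate F5. A Dieckmann-type condensation (LiHMDS, THF, −78 → 0 °C), of the kind that converts O-malonyl salicylates into 4-hydroxycoumarin-3-carboxylates, then closes the ring onto the methyl ester and gives 12 with loss of methanol.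

Step 10.
- What may go wrong: slow O-vinylation of a chelated phenoxide that is flanked on both sides, with base-induced degradation of the aldehyde at 70 °C competing.
- Fallback, changing the order of events: it sets out from 18 and comes back at 23. Compound 18 is reduced (NaBH4, MeOH, 0 °C) to 2-(hydroxymethyl)-6-(methoxymethoxy)-4-methylphenol F6. The primary hydroxyl is silylated (TBSCl, 1.05 equiv, imidazole, CH2Cl2, 0 °C) to 2-({[tert-butyl(dimethyl)silyl]oxy}methyl)-6-(methoxymethoxy)-4-methylphenol F7. The now electron-rich phenoxide of F7 (KH, THF) is treated with 19 at rt and gives 23 directly.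

Step 13.
- What may go wrong: loss of the terminal ynol ether during work-up and concentration (hydration to the aryl acetate, oligomerisation), and some competing ring lithiation next to the acetal.
- Fallback, isolating a protected form instead of the free alkyne: it sets out from 23 and comes back at 26. Compound 23 is taken to the acetylide 25 as in step 13, and 25 is quenched with TMSCl to give the storable C-silyl ynol ether tert-butyl(dimethyl){[3-(methoxymethoxy)-5-methyl-2-{[(trimethylsilyl)ethynyl]oxy}phenyl]methoxy}silane F8. F8 is desilylated at carbon (K2CO3, MeOH, 0 °C) immediately before step 14 to give 26.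

Step 15.
- What may go wrong: ionisation of the benzylic alcohol in acidic methanol (methyl ether formation, self-alkylation of the electron-rich ring), and acid-catalysed closure of the prenyl group onto the freed C2 phenol.
- Fallback, avoiding protic acid altogether: it sets out from 28 and comes back at 30. The acetal of 28 is cleaved with TMSOTf and 2,2′-bipyridyl (CH2Cl2, 0 °C, then H2O) while the benzylic oxygen is still silylated. This gives prop-2-enyl 2-acetoxy-6-[2-({[tert-butyl(dimethyl)silyl]oxy}methyl)-6-hydroxy-4-methylphenoxy]-3-(3-methylbut-2-enyl)benzoate F9. The silyl ether is then removed with Et3N·3HF (THF, rt) to give prop-2-enyl 2-acetoxy-6-[2-hydroxy-6-(hydroxymethyl)-4-methylphenoxy]-3-(3-methylbut-2-enyl)benzoate F10. The reagents of step 16 remove the allyl and acetyl groups of F10 together and give 30.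

## Further compounds

F1 | step 14 | prop-2-enyl 5-(3-methylbut-2-enyl)-2-oxo-4-{[(trifluoromethyl)sulfonyl]oxy}-2H-pyran-3-carboxylate | C=CCOC(=O)C1=C(OS(=O)(=O)C(F)(F)F)C(CC=C(C)C)=COC1=O
F2 | step 14 | prop-2-enyl 6-[2-({[tert-butyl(dimethyl)silyl]oxy}methyl)-6-(methoxymethoxy)-4-methylphenoxy]-3-(3-methylbut-2-enyl)-2-{[(trifluoromethyl)sulfonyl]oxy}benzoate | CC(C)=CCc1ccc(Oc2c(OCOC)cc(C)cc2CO[Si](C)(C)C(C)(C)C)c(C(=O)OCC=C)c1OS(=O)(=O)C(F)(F)F
F3 | step 14 | prop-2-enyl 2-hydroxy-6-[2-({[tert-butyl(dimethyl)silyl]oxy}methyl)-6-(methoxymethoxy)-4-methylphenoxy]-3-(3-methylbut-2-enyl)benzoate | CC(C)=CCc1ccc(Oc2c(OCOC)cc(C)cc2CO[Si](C)(C)C(C)(C)C)c(C(=O)OCC=C)c1O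
F4 | step 5 | prop-2-enyl 3-chloro-3-oxopropanoate | C=CCOC(=O)CC(=O)Cl
F5 | step 5 | methyl (2Z)-5-methyl-2-({[3-oxo-3-(prop-2-enyloxy)propanoyl]oxy}methylidene)hex-4-enoate | COC(=O)/C(CC=C(C)C)=C\OC(=O)CC(=O)OCC=C
F6 | step 10 | 2-(hydroxymethyl)-6-(methoxymethoxy)-4-methylphenol | COCOc1cc(C)cc(CO)c1O
F7 | step 10 | 2-({[tert-butyl(dimethyl)silyl]oxy}methyl)-6-(methoxymethoxy)-4-methylphenol | COCOc1cc(C)cc(CO[Si](C)(C)C(C)(C)C)c1O
F8 | step 13 | tert-butyl(dimethyl){[3-(methoxymethoxy)-5-methyl-2-{[(trimethylsilyl)ethynyl]oxy}phenyl]methoxy}silane | C[Si](C)(C)C#COc1c(OCOC)cc(C)cc1CO[Si](C)(C)C(C)(C)C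
F9 | step 15 | prop-2-enyl 2-acetoxy-6-[2-({[tert-butyl(dimethyl)silyl]oxy}methyl)-6-hydroxy-4-methylphenoxy]-3-(3-methylbut-2-enyl)benzoate | CC(C)=CCc1ccc(Oc2c(O)cc(C)cc2CO[Si](C)(C)C(C)(C)C)c(C(=O)OCC=C)c1OC(C)=O
F10 | step 15 | prop-2-enyl 2-acetoxy-6-[2-hydroxy-6-(hydroxymethyl)-4-methylphenoxy]-3-(3-methylbut-2-enyl)benzoate | CC(C)=CCc1ccc(Oc2c(O)cc(C)cc2CO)c(C(=O)OCC=C)c1OC(C)=O
A1 | alternative 1 | 2,2-dimethyl-8-(3-methylbut-2-enyl)-5-(2-oxopropoxy)-4H-1,3-benzodioxin-4-one | CC(C)=CCc1ccc(OCC(C)=O)c2C(=O)OC(C)(C)Oc12
A2 | alternative 1 | 5-{[tert-butyl(dimethyl)silyl]oxy}pent-3-yn-2-one | CC(=O)C#CCO[Si](C)(C)C(C)(C)C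
A3 | alternative 1 | 5-[2-({[tert-butyl(dimethyl)silyl]oxy}methyl)-6-hydroxy-4-methylphenoxy]-2,2-dimethyl-8-(3-methylbut-2-enyl)-4H-1,3-benzodioxin-4-one | CC(C)=CCc1ccc(Oc3c(O)cc(C)cc3CO[Si](C)(C)C(C)(C)C)c2C(=O)OC(C)(C)Oc12
A4 | alternative 2 | [2,6-bis(methoxymethoxy)-3-(3-methylbut-2-enyl)phenyl][2-({[tert-butyl(dimethyl)silyl]oxy}methyl)-6-hydroxy-4-methylphenyl]methanone | CC(C)=CCc1ccc(OCOC)c(C(=O)c2c(O)cc(C)cc2CO[Si](C)(C)C(C)(C)C)c1OCOC
A5 | alternative 2 | racemic 2′-({[tert-butyl(dimethyl)silyl]oxy}methyl)-4-(methoxymethoxy)-4′-methyl-5-(3-methylbut-2-enyl)-3H-spiro[1-benzofuran-2,1′-cyclohexa-2′,4′-diene]-3,6′-dione | CC(C)=CCc1ccc2OC3(C(=O)C=C(C)C=C3CO[Si](C)(C)C(C)(C)C)C(=O)c2c1OCOC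
A6 | alternative 2 | 6-[2-({[tert-butyl(dimethyl)silyl]oxy}methyl)-6-hydroxy-4-methylphenoxy]-2-(methoxymethoxy)-3-(3-methylbut-2-enyl)benzoic acid | CC(C)=CCc1ccc(Oc2c(O)cc(C)cc2CO[Si](C)(C)C(C)(C)C)c(C(=O)O)c1OCOC
A7 | alternative 3 | racemic 4-(3-methylbut-2-enyl)cyclobut-2-en-1-one | CC(C)=CCC1C=CC1=O
A8 | alternative 3 | 5-[2-({[tert-butyl(dimethyl)silyl]oxy}methyl)-6-(methoxymethoxy)-4-methylphenoxy]-2-(3-methylbut-2-enyl)phenol | CC(C)=CCc1ccc(Oc2c(OCOC)cc(C)cc2CO[Si](C)(C)C(C)(C)C)cc1O
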